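## The problem

Betaethrin A (24) is a diaryl ether with no stereocentre, so no stereocentre has to be set and none can direct another. Ring A is a methyl salicylate (ester at C1, hydroxyl at C2, methyl at C4) that carries the ether oxygen at C6. Ring B is a 4'-methoxyphenyl unit whose C1' ether oxygen is flanked by a free hydroxyl at C2' and an acetoxymethyl group at C6'. The ether bond is the difficult one: it lies next to the ester on ring A and between two ortho substituents on ring B. Ring B is too electron-rich to act as the electrophile, and ring A has only the ester to activate it. The selectivity problems are positional: four ring oxygens must end as two free phenols, one methyl ether and the bridge, and each ring has a contiguous trisubstituted edge that must be built without isomers. The benzylic acetate is the most fragile group. It is a benzyl ester, so hydrogenolysis, strong Lewis acids and alkoxide bases threaten it. A free C6' hydroxymethyl group under base can also reach across the bridge to the C1 ester and close an eight-membered lactone. The enabling feature is the C6(O)–C1(carboxyl)–C2(O) sequence of ring A with the methyl at C4: this is the pattern left when an oxygen nucleophile and a carbon electrophile add across the triple bond of a 3-alkoxy-5-methylbenzyne.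

## Retrosynthesis

**24 from 23.** The last cut removes the methyl group from the C2 oxygen and the benzyl group from the C2' oxygen of 23. One boron halide can do both: chelation to the C1 ester activates only the C2 methyl ether, and the benzyl ether falls at low temperature with a cation scavenger. The C4' methyl ether has no chelating neighbour. The acetate is placed before the phenols are freed because acetylating a triol would need selection between three hydroxyls. The forward step must leave the benzylic acetate untouched; its carbon is meta to both ring B oxygens, so ionisation is not assisted.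

**23 back to 20.** Three functional-group bonds are cut in turn: the acetyl C–O bond (23 to alcohol 22), the Si–O bond (22 to silyl ether 21) and the ester O–CH3 bond (21 to acid 20). Esterification comes first so that the carboxylate is capped before the hydroxymethyl group is exposed. Alkylation of the carboxylate is chosen because the acid is flanked on both sides. Nothing here adds skeleton; the steps only need to be mild and ordered so that no free alkoxide meets the ester.

**20 to 8, 15 and 16.** The O–C6 ether bond and the C1–carboxyl bond are cut together. This reveals aryne 18 (released from silyl triflate 8), the phenoxide 17 of phenol 15, and carbon dioxide 16. The neighbouring cut, at O–C1', would make electron-rich ring B the electrophile and is not viable. An SNAr or copper-mediated union at O–C6 needs a pre-made 2-halo-6-alkoxybenzoate and still has to force a doubly ortho-substituted phenoxide onto it. The aryne cut forms the hindered ether at ambient temperature, installs the carboxyl carbon in the same event, and reduces the problem to two monocyclic arenes. The forward reaction must be regioselective across the aryne and must carboxylate, not protonate, the aryl anion.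

**8 to 1.** The C–Si bond and the O–S bond of 8 are cut. Silyl carbamate 6 comes from carbamate 2 by directed metalation at the carbon between the two oxygen substituents, and 2 from commercial phenol 1. The competing route through an ortho-halophenol would need a bromination at the most hindered ring position. The carbamate places silicon there by cooperative direction and is then exchanged for triflate in one flask.

**15 to 12.** The Si–O bond of 15 leads to diol 14, reduction leads back to salicylaldehyde 13, and the C6'–CHO bond is cut to phenol 12. In 12 only one position ortho to the hydroxyl is free, so an ortho-specific formylation can give one isomer only.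

**12 to 9.** The C1'–O bond is traced to a formyl carbon: aryl formate 11 arises by oxygen insertion into aldehyde 10, the benzyl ether of commercial 9. This order labels the three ring B oxygens from the start. The benzyl group goes onto the only phenol of 9, and the future bridging oxygen is created afterwards. A route that introduces both ortho groups symmetrically onto a para-alkoxyphenol would instead need a mono-oxidation and a selective mono-alkylation of a catechol.

## Roads not taken

Alternative 1: Ring B is cut at C1'–C2', C2'–C3' and C4'–C5'. Photolysis of diazo enone A2 would give, by Wolff rearrangement, an aryloxy vinylketene that adds methoxyacetylene A3. The cyclobutenone would open and reclose by 6π electrocyclisation to phenol A1 (Danheiser benzannulation). Merits: the hindered ether is never formed by coupling, because ring B is grown around an existing aryl vinyl ether oxygen. The alkyne polarity fixes the C4' methoxy group, and A1 has both phenols free. Weak points: A2 must be assembled linearly on a finished ring A, so convergence is lost. A ketene is generated in the presence of a salicylate hydroxyl, which would probably need protection. A3 is volatile and labile. A1 still needs acetylation of a primary alcohol in the presence of two phenols. In reaction precedent this road is better placed, since the benzannulation is a known reaction type. The chosen plan offers two short independent branches from commercial arenes and a union at ambient temperature.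

Alternative 2: Ring A is cut at C1–C2 and C5–C6. Vinylketene acetal A5 would add to aryloxypropiolate A6 with matched polarity, and loss of methanol and the silyl group would give salicylate A4. Merits: ring A arrives with its ester and free C2 hydroxyl in place, so carboxylation, esterification and chelation-controlled demethylation all disappear and the endgame is shorter by about two steps. That is a real advantage. Weak points: A6 is a push–pull alkyne whose β-oxygen lowers its dienophilicity. An open-chain Mukaiyama–Michael pathway competes with cycloaddition. A6 must itself be made from the hindered phenol by a non-trivial ynol ether synthesis. A4 also needs debenzylation next to a benzylic acetate. The chosen plan has the longer endgame but both of its coupling partners are of well-known types, and the aryne is electrophilic enough to accept a crowded nucleophile.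

Alternative 3: Ring A is cut at C1–C6 and C4–C5. Pyrone A8 would react as an electron-poor diene with ethynyl ether A9, and the bridged lactone would lose carbon dioxide to give A7, the same compound as ester 21 of the chosen route. Merits: the reaction class is known, the regiochemistry follows from polarity, and the ester is reached in one step from the two partners where the chosen route needs two. On the count of new chemistry this road is the safer one. Weak points: the 4-methoxy and 6-methyl groups of A8 raise its LUMO, so the inverse-demand addition needs heat. Under heat an aryl ethynyl ether such as A9 tends to oligomerise. A9 also costs two further steps from phenol 15, one of them with an alkyllithium. The chosen plan offers shelf-stable partners, reaction at 0 °C to room temperature, regiocontrol built into the aryne, and a short fallback through known chemistry.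

Key step: step 9

Assumption: rotation about the diaryl ether bonds of 24 is taken to be fast at room temperature, so the target has no stereogenic element and only constitution has to be controlled.

## Route

Step 1
Reactants: 1 3-methoxy-5-methylphenol
Product: 2 3-methoxy-5-methylphenyl N-(propan-2-yl)carbamate
Conditions: i-PrNCO, Et3N (cat.), CH2Cl2, rt
Reagents that add atoms: isopropyl isocyanate, CC(C)N=C=O
Why: Base-catalysed carbamoylation of an unhindered phenol by an isocyanate; the N–H carbamate is both the ortho-director for step 2 and a group that can later be expelled as the isocyanate.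

Step 2
Reactants: 2 3-methoxy-5-methylphenyl N-(propan-2-yl)carbamate
Product: 6 3-methoxy-5-methyl-2-(trimethylsilyl)phenyl N-(propan-2-yl)carbamate, via N-silyl carbamate 3 (not isolated), via aryllithium 4 (not isolated), via N-silyl C-silyl carbamate 5 (not isolated)
Conditions: TBSOTf, TMEDA, Et2O, 0 °C to rt; then n-BuLi, TMEDA, −78 °C; TMSCl, −78 °C to rt; aq. NaHSO4
Reagents that add atoms: chlorotrimethylsilane, C[Si](C)(C)Cl
Why: Directed ortho-metalation: N-silylation in the flask masks the N–H, the carbamate and methoxy groups direct n-BuLi cooperatively to the one carbon between them, TMSCl traps the aryllithium, and the N–Si bond is hydrolysed on work-up.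

Step 3
Reactants: 6 3-methoxy-5-methyl-2-(trimethylsilyl)phenyl N-(propan-2-yl)carbamate
Product: 8 3-methoxy-5-methyl-2-(trimethylsilyl)phenyl trifluoromethanesulfonate, via silylphenol 7 (not isolated)
Conditions: DBU, Et2NH, MeCN, 40 °C; then PhNTf2, rt
Reagents that add atoms: N-phenylbis(trifluoromethanesulfonimide), O=S(=O)(N(c1ccccc1)S(=O)(=O)C(F)(F)F)C(F)(F)F
Why: E1cB loss of isopropyl isocyanate from the N–H carbamate (scavenged by Et2NH as a urea) frees the phenoxide, which is triflated in the same flask; this known one-pot carbamate-to-triflate exchange avoids handling the protodesilylation-prone silylphenol.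

Step 4
Reactants: 9 2-hydroxy-4-methoxybenzaldehyde
Product: 10 2-(benzyloxy)-4-methoxybenzaldehyde
Conditions: BnBr, K2CO3, DMF, rt
Reagents that add atoms: benzyl bromide, BrCc1ccccc1
Why: Williamson etherification of the only phenol present; the benzyl group marks the oxygen that becomes the C2' hydroxyl of the target.

Step 5
Reactants: 10 2-(benzyloxy)-4-methoxybenzaldehyde
Product: 12 2-(benzyloxy)-4-methoxyphenol, via aryl formate 11 (not isolated)
Conditions: mCPBA, CH2Cl2, rt; then K2CO3 (cat.), MeOH, rt
Reagents that add atoms: 3-chloroperoxybenzoic acid, OOC(=O)c1cccc(Cl)c1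
Why: Baeyer–Villiger (Dakin-type) oxidation: the aryl group, carrying ortho and para alkoxy donors, migrates in preference to hydrogen, and mild methanolysis of the formate gives the phenol whose oxygen becomes the ether bridge.

Step 6
Reactants: 12 2-(benzyloxy)-4-methoxyphenol
Product: 13 3-(benzyloxy)-2-hydroxy-5-methoxybenzaldehyde
Conditions: MgCl2, Et3N, (CH2O)n, MeCN, reflux
Reagents that add atoms: formaldehyde (as paraformaldehyde), C=O
Why: Magnesium-mediated ortho-formylation (Casnati–Skattebøl reaction): formaldehyde is delivered within the magnesium phenoxide to the ortho carbon and a second formaldehyde accepts hydride; only one ortho position is free, so one regioisomer can form.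

Step 7
Reactants: 13 3-(benzyloxy)-2-hydroxy-5-methoxybenzaldehyde
Product: 14 2-(benzyloxy)-6-(hydroxymethyl)-4-methoxyphenol
Conditions: NaBH4, THF/MeOH, 0 °C
Reagents that add atoms: none
Why: Borohydride reduction of an aryl aldehyde to the benzylic alcohol; nothing else in the molecule is reducible under these conditions.

Step 8
Reactants: 14 2-(benzyloxy)-6-(hydroxymethyl)-4-methoxyphenol
Product: 15 2-(benzyloxy)-6-{[(tert-butyldimethylsilyl)oxy]methyl}-4-methoxyphenol
Conditions: TBSCl (1.05 equiv), imidazole, CH2Cl2, 0 °C
Reagents that add atoms: tert-butyldimethylsilyl chloride, CC(C)(C)[Si](C)(C)Cl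
Why: Chemoselective silylation: the primary alcohol reacts faster than the phenol, which is crowded by two ortho substituents; selective silylation of the alcohol of 2-hydroxybenzyl alcohols is established behaviour.

Step 9
Reactants: 8 3-methoxy-5-methyl-2-(trimethylsilyl)phenyl trifluoromethanesulfonate; 15 2-(benzyloxy)-6-{[(tert-butyldimethylsilyl)oxy]methyl}-4-methoxyphenol; 16 carbon dioxide
Product: 20 2-{2-(benzyloxy)-6-{[(tert-butyldimethylsilyl)oxy]methyl}-4-methoxyphenoxy}-6-methoxy-4-methylbenzoic acid, via potassium phenoxide 17 (not isolated), via 3-methoxy-5-methylbenzyne 18 (not isolated), via potassium carboxylate 19 (not isolated)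
Conditions: 15, KH (1.0 equiv), THF, 0 °C; then KF, 18-crown-6, CO2 (1 atm), slow addition of 8, 0 °C to rt; aq. HCl to pH 4
Reagents that add atoms: none
Why: Proposed new method: fluoride attacks the silicon of 8 and triflate leaves to give aryne 18, whose triple bond is distorted by the inductively withdrawing methoxy group so that the carbon remote from it is the more electrophilic terminus; phenoxide 17 bonds there (O–C6) and leaves the carbanion at C1, between the methoxy and the new aryloxy group. That anion, stabilised inductively by two flanking oxygens, is intercepted by dissolved CO2 (C1–carboxyl bond) to give carboxylate 19, and acidification to pH 4 releases 20 with the silyl ether intact. The closest known reaction types are the three-component coupling of arynes, amines and CO2 to anthranilic acids under KF/18-crown-6 in THF and the regioselective O-arylation of phenoxides by 3-alkoxyarynes; the new element is a phenoxide as nucleophile in the carboxylative version. No ring is closed and no stereocentre is created. Two selectivities are needed: regiochemistry across the aryne, which the C3 methoxy group secures, and carboxylation over protonation of the aryl anion, which is secured by converting 15 fully into 17 with KH so that no O–H remains, by THF in place of the more acidic acetonitrile, by CO2 saturation and by slow addition of 8. The doubly ortho-substituted phenoxide should be accepted because attack on an aryne is sterically undemanding.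

Step 10
Reactants: 20 2-{2-(benzyloxy)-6-{[(tert-butyldimethylsilyl)oxy]methyl}-4-methoxyphenoxy}-6-methoxy-4-methylbenzoic acid
Product: 21 methyl 2-{2-(benzyloxy)-6-{[(tert-butyldimethylsilyl)oxy]methyl}-4-methoxyphenoxy}-6-methoxy-4-methylbenzoate
Conditions: MeI, K2CO3, DMF, rt
Reagents that add atoms: iodomethane, CI
Why: SN2 alkylation of the carboxylate, the standard esterification for 2,6-disubstituted benzoic acids that resist Fischer conditions; no phenol is free to compete.

Step 11
Reactants: 21 methyl 2-{2-(benzyloxy)-6-{[(tert-butyldimethylsilyl)oxy]methyl}-4-methoxyphenoxy}-6-methoxy-4-methylbenzoate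
Product: 22 methyl 2-[2-(benzyloxy)-6-(hydroxymethyl)-4-methoxyphenoxy]-6-methoxy-4-methylbenzoate
Conditions: TBAF, AcOH (1:1), THF, 0 °C to rt
Reagents that add atoms: none
Why: Fluoride-mediated desilylation; the acetic acid buffer keeps the alkoxide concentration low so that the new alcohol does not transesterify onto the C1 ester to form the eight-membered lactone.

Step 12
Reactants: 22 methyl 2-[2-(benzyloxy)-6-(hydroxymethyl)-4-methoxyphenoxy]-6-methoxy-4-methylbenzoate
Product: 23 methyl 2-[2-(acetoxymethyl)-6-(benzyloxy)-4-methoxyphenoxy]-6-methoxy-4-methylbenzoate
Conditions: Ac2O, pyridine, 4-(dimethylamino)pyridine (cat.), CH2Cl2, 0 °C to rt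
Reagents that add atoms: acetic anhydride, CC(=O)OC(C)=O
Why: Nucleophile-catalysed acetylation of the only hydroxyl in the molecule, so no selectivity is required.

Step 13
Reactants: 23 methyl 2-[2-(acetoxymethyl)-6-(benzyloxy)-4-methoxyphenoxy]-6-methoxy-4-methylbenzoate
Product: 24 betaethrin A, methyl 2-[2-(acetoxymethyl)-6-hydroxy-4-methoxyphenoxy]-6-hydroxy-4-methylbenzoate
Conditions: BCl3, pentamethylbenzene, CH2Cl2, −78 °C to −20 °C; aq. NaHCO3
Reagents that add atoms: none
Why: Lewis-acid ether cleavage: boron chelated between the ester carbonyl and the C2 methoxy group lets chloride remove only that methyl group, and the C2' benzyl ether is cleaved at low temperature with the benzyl cation trapped by pentamethylbenzene (Friedel–Crafts); the C4' methyl ether has no chelating neighbour and the acetoxymethyl carbon, meta to both ring B oxygens, is poorly ionisable.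

## Compound list

1 | 3-methoxy-5-methylphenol | COc1cc(C)cc(O)c1 | starting material
2 | 3-methoxy-5-methylphenyl N-(propan-2-yl)carbamate | COc1cc(C)cc(OC(=O)NC(C)C)c1 | intermediate
3 | 3-methoxy-5-methylphenyl N-(tert-butyldimethylsilyl)-N-(propan-2-yl)carbamate | COc1cc(C)cc(OC(=O)N(C(C)C)[Si](C)(C)C(C)(C)C)c1 | intermediate
4 | [2-({[tert-butyl(dimethyl)silyl](propan-2-yl)carbamoyl}oxy)-6-methoxy-4-methylphenyl]lithium | COc1cc(C)cc(OC(=O)N(C(C)C)[Si](C)(C)C(C)(C)C)c1[Li] | intermediate
5 | 3-methoxy-5-methyl-2-(trimethylsilyl)phenyl N-(tert-butyldimethylsilyl)-N-(propan-2-yl)carbamate | COc1cc(C)cc(OC(=O)N(C(C)C)[Si](C)(C)C(C)(C)C)c1[Si](C)(C)C | intermediate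
6 | 3-methoxy-5-methyl-2-(trimethylsilyl)phenyl N-(propan-2-yl)carbamate | COc1cc(C)cc(OC(=O)NC(C)C)c1[Si](C)(C)C | intermediate
7 | 3-methoxy-5-methyl-2-(trimethylsilyl)phenol | COc1cc(C)cc(O)c1[Si](C)(C)C | intermediate
8 | 3-methoxy-5-methyl-2-(trimethylsilyl)phenyl trifluoromethanesulfonate | COc1cc(C)cc(OS(=O)(=O)C(F)(F)F)c1[Si](C)(C)C | intermediate
9 | 2-hydroxy-4-methoxybenzaldehyde | COc1ccc(C=O)c(O)c1 | starting material
10 | 2-(benzyloxy)-4-methoxybenzaldehyde | COc1ccc(C=O)c(OCc2ccccc2)c1 | intermediate
11 | 2-(benzyloxy)-4-methoxyphenyl formate | COc1ccc(OC=O)c(OCc2ccccc2)c1 | intermediate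
12 | 2-(benzyloxy)-4-methoxyphenol | COc1ccc(O)c(OCc2ccccc2)c1 | intermediate
13 | 3-(benzyloxy)-2-hydroxy-5-methoxybenzaldehyde | COc1cc(C=O)c(O)c(OCc2ccccc2)c1 | intermediate
14 | 2-(benzyloxy)-6-(hydroxymethyl)-4-methoxyphenol | COc1cc(CO)c(O)c(OCc2ccccc2)c1 | intermediate
15 | 2-(benzyloxy)-6-{[(tert-butyldimethylsilyl)oxy]methyl}-4-methoxyphenol | COc1cc(OCc2ccccc2)c(O)c(CO[Si](C)(C)C(C)(C)C)c1 | intermediate
16 | carbon dioxide | O=C=O | starting material
17 | potassium 2-(benzyloxy)-6-{[(tert-butyldimethylsilyl)oxy]methyl}-4-methoxyphenolate | [K+].[O-]c1c(OCc2ccccc2)cc(OC)cc1CO[Si](C)(C)C(C)(C)C | intermediate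
18 | 3-methoxy-5-methylbenzyne (1,2-didehydro-3-methoxy-5-methylbenzene) | COC1=CC(C)=CC#C1 | intermediate
19 | potassium 2-{2-(benzyloxy)-6-{[(tert-butyldimethylsilyl)oxy]methyl}-4-methoxyphenoxy}-6-methoxy-4-methylbenzoate | [K+].[O-]C(=O)c1c(OC)cc(C)cc1Oc1c(OCc2ccccc2)cc(OC)cc1CO[Si](C)(C)C(C)(C)C | intermediate
20 | 2-{2-(benzyloxy)-6-{[(tert-butyldimethylsilyl)oxy]methyl}-4-methoxyphenoxy}-6-methoxy-4-methylbenzoic acid | COc1cc(C)cc(Oc2c(OCc3ccccc3)cc(OC)cc2CO[Si](C)(C)C(C)(C)C)c1C(=O)O | intermediate
21 | methyl 2-{2-(benzyloxy)-6-{[(tert-butyldimethylsilyl)oxy]methyl}-4-methoxyphenoxy}-6-methoxy-4-methylbenzoate | COC(=O)c1c(OC)cc(C)cc1Oc1c(OCc2ccccc2)cc(OC)cc1CO[Si](C)(C)C(C)(C)C | intermediate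
22 | methyl 2-[2-(benzyloxy)-6-(hydroxymethyl)-4-methoxyphenoxy]-6-methoxy-4-methylbenzoate | COC(=O)c1c(OC)cc(C)cc1Oc1c(OCc2ccccc2)cc(OC)cc1CO | intermediate
23 | methyl 2-[2-(acetoxymethyl)-6-(benzyloxy)-4-methoxyphenoxy]-6-methoxy-4-methylbenzoate | COC(=O)c1c(OC)cc(C)cc1Oc1c(OCc2ccccc2)cc(OC)cc1COC(C)=O | intermediate
24 | betaethrin A, methyl 2-[2-(acetoxymethyl)-6-hydroxy-4-methoxyphenoxy]-6-hydroxy-4-methylbenzoate | COC(=O)c1c(O)cc(C)cc1Oc1c(O)cc(OC)cc1COC(C)=O | target

## Step count and risks

Total: 13 steps. Longest linear sequence: 10 steps (steps 4 to 13, from 9 to 24). The aryne precursor branch (steps 1 to 3) joins at step 9.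

**Step 9 (key step, new method).** The most likely failure is proton transfer to the aryl anion before CO2 captures it. Possible proton sources are the benzylic C–H bonds of the benzyl ether, traces of water, or residual phenol. This would give the ether without the carboxyl group. Further risks are reversible capture of CO2 by the phenoxide, which lowers its nucleophilicity, arylation of the product carboxylate by a second aryne, and fluoride-induced loss or migration of the silyl group. Fallback by known chemistry, setting out from phenol 15: commercial 1-fluoro-3-methoxy-5-methylbenzene F1 is lithiated between fluorine and methoxy (n-BuLi, THF, −78 °C) and formylated with DMF to give 2-fluoro-6-methoxy-4-methylbenzaldehyde F2. The potassium salt of 15 (K2CO3, DMF, 90 °C) displaces the aldehyde-activated fluoride by SNAr to give 2-{2-(benzyloxy)-6-{[(tert-butyldimethylsilyl)oxy]methyl}-4-methoxyphenoxy}-6-methoxy-4-methylbenzaldehyde F3. Pinnick oxidation (NaClO2, NaH2PO4, 2-methylbut-2-ene, t-BuOH/H2O) then returns to the route at acid 20.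

**Step 13.** The benzylic acetate is a benzyl ester and may be cleaved or converted to the chloride by BCl3, through chloride displacement at the activated acetate. The chelation-controlled demethylation may also stall because the ester is twisted out of the ring plane. Fallback, setting out from ester 21: the BCl3/pentamethylbenzene cleavage is run before any acetate exists and should give methyl 2-{2-{[(tert-butyldimethylsilyl)oxy]methyl}-6-hydroxy-4-methoxyphenoxy}-6-hydroxy-4-methylbenzoate F4. HF·pyridine in THF then gives the triol methyl 2-hydroxy-6-[2-hydroxy-6-(hydroxymethyl)-4-methoxyphenoxy]-4-methylbenzoate F5. Immobilised Candida antarctica lipase B with vinyl acetate (MTBE, 35 °C) acetylates the aliphatic hydroxyl and not the phenols, which arrives at 24.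

**Step 8.** Competing silylation of the phenol, or silyl migration from the benzylic oxygen to the phenolic oxygen, would erode the selectivity. Fallback, setting out from diol 14: excess TBSCl and imidazole in DMF give the bis-silyl ether {[3-(benzyloxy)-2-[(tert-butyldimethylsilyl)oxy]-5-methoxyphenyl]methoxy}(tert-butyl)dimethylsilane F6. K2CO3 in MeOH then cleaves only the aryl silyl ether and returns to 15.

**Step 6.** With this electron-rich phenol the formylation may run on to formaldehyde acetals or stop before the hydride-transfer stage, and the hydroquinone-type ring may oxidise in hot base. Fallback, setting out from phenol 12: phenylboronic acid, paraformaldehyde and catalytic propionic acid in refluxing toluene with removal of water should give, by boron-templated ortho-hydroxymethylation, 8-(benzyloxy)-6-methoxy-2-phenyl-4H-1,3,2-benzodioxaborinine F7. Exchange with propane-1,3-diol releases diol 14 directly, bypassing 13 and step 7.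

## Further compounds

F1 | step 9 | 1-fluoro-3-methoxy-5-methylbenzene | COc1cc(C)cc(F)c1
F2 | step 9 | 2-fluoro-6-methoxy-4-methylbenzaldehyde | COc1cc(C)cc(F)c1C=O
F3 | step 9 | 2-{2-(benzyloxy)-6-{[(tert-butyldimethylsilyl)oxy]methyl}-4-methoxyphenoxy}-6-methoxy-4-methylbenzaldehyde | COc1cc(C)cc(Oc2c(OCc3ccccc3)cc(OC)cc2CO[Si](C)(C)C(C)(C)C)c1C=O
F4 | step 13 | methyl 2-{2-{[(tert-butyldimethylsilyl)oxy]methyl}-6-hydroxy-4-methoxyphenoxy}-6-hydroxy-4-methylbenzoate | COC(=O)c1c(O)cc(C)cc1Oc1c(O)cc(OC)cc1CO[Si](C)(C)C(C)(C)C
F5 | step 13 | methyl 2-hydroxy-6-[2-hydroxy-6-(hydroxymethyl)-4-methoxyphenoxy]-4-methylbenzoate | COC(=O)c1c(O)cc(C)cc1Oc1c(O)cc(OC)cc1CO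
F6 | step 8 | {[3-(benzyloxy)-2-[(tert-butyldimethylsilyl)oxy]-5-methoxyphenyl]methoxy}(tert-butyl)dimethylsilane | COc1cc(OCc2ccccc2)c(O[Si](C)(C)C(C)(C)C)c(CO[Si](C)(C)C(C)(C)C)c1
F7 | step 6 | 8-(benzyloxy)-6-methoxy-2-phenyl-4H-1,3,2-benzodioxaborinine | COc1cc2c(OB(c3ccccc3)OC2)c(OCc2ccccc2)c1
A1 | alternative 1 | methyl 2-{2-{[(tert-butyldimethylsilyl)oxy]methyl}-6-hydroxy-4-methoxyphenoxy}-6-hydroxy-4-methylbenzoate | COC(=O)c1c(O)cc(C)cc1Oc1c(O)cc(OC)cc1CO[Si](C)(C)C(C)(C)C
A2 | alternative 1 | methyl 2-{[(1E)-2-{[(tert-butyldimethylsilyl)oxy]methyl}-4-diazo-3-oxobut-1-en-1-yl]oxy}-6-hydroxy-4-methylbenzoate | COC(=O)c1c(O)cc(C)cc1O/C=C(/C(=O)C=[N+]=[N-])CO[Si](C)(C)C(C)(C)C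
A3 | alternative 1 | methoxyacetylene (methoxyethyne) | COC#C
A4 | alternative 2 | methyl 2-{2-(benzyloxy)-6-{[(tert-butyldimethylsilyl)oxy]methyl}-4-methoxyphenoxy}-6-hydroxy-4-methylbenzoate | COC(=O)c1c(O)cc(C)cc1Oc1c(OCc2ccccc2)cc(OC)cc1CO[Si](C)(C)C(C)(C)C
A5 | alternative 2 | [(1-methoxy-3-methylbuta-1,3-dien-1-yl)oxy]trimethylsilane | COC(O[Si](C)(C)C)=CC(C)=C
A6 | alternative 2 | methyl 3-{2-(benzyloxy)-6-{[(tert-butyldimethylsilyl)oxy]methyl}-4-methoxyphenoxy}prop-2-ynoate | COC(=O)C#COc1c(OCc2ccccc2)cc(OC)cc1CO[Si](C)(C)C(C)(C)C
A7 | alternative 3 | methyl 2-{2-(benzyloxy)-6-{[(tert-butyldimethylsilyl)oxy]methyl}-4-methoxyphenoxy}-6-methoxy-4-methylbenzoate | COC(=O)c1c(OC)cc(C)cc1Oc1c(OCc2ccccc2)cc(OC)cc1CO[Si](C)(C)C(C)(C)C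
A8 | alternative 3 | methyl 4-methoxy-6-methyl-2-oxo-2H-pyran-3-carboxylate | COC(=O)C1=C(OC)C=C(C)OC1=O
A9 | alternative 3 | {[3-(benzyloxy)-2-(ethynyloxy)-5-methoxyphenyl]methoxy}(tert-butyl)dimethylsilane | C#COc1c(OCc2ccccc2)cc(OC)cc1CO[Si](C)(C)C(C)(C)C
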